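**Retrosynthetic overview**
1. C5–OCH3: the methyl ether is a vinylogous ester. It is cut back to 3-docosyl-2,5-dihydroxy-1,4-benzoquinone and MeOH, and the docosyl neighbour shields the other OH.
2. C3–CH2 (key disconnection): enolic ring carbon plus aldehyde, a reductive Knoevenagel alkylation of C2h-symmetric 2,5-dihydroxy-1,4-benzoquinone with docosanal. One of two equivalent C–H positions reacts and the symmetry is broken. Lines 1 and 2 are run forward in one flask.
3. 2,5-Dihydroxy-1,4-benzoquinone comes from hydroquinone by a six-electron oxidative dearomatisation with alkaline H2O2.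
4. Rings: none is built. The only carbocycle is the benzene ring of hydroquinone. No protecting groups and no organometallic reagents are used.

Assumption: the target has no stereocentre and no stereogenic double bond, so nothing has to be induced or resolved; the side chain is read as unbranched docosyl (22 carbons outside the ring), and docosanal (behenaldehyde, CAS 57402-36-5) is taken as a catalogue fatty aldehyde.

**Route**

Step 1
Reactants: 1 hydroquinone (benzene-1,4-diol)
Product: 3 2,5-dihydroxy-1,4-benzoquinone, via disodium salt 2 (not isolated)
Conditions: 30% aq. H2O2 (3.3 equiv, slow addition), 50% aq. NaOH, 40–50 °C, 2 h; then conc. HCl, 0 °C, pH 1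
Reagents that add atoms: hydrogen peroxide, OO; sodium hydroxide, [Na+].[OH-] (sodium of 2 only)
Why: Oxidative dearomatisation: alkaline peroxide takes the electron-rich diphenolate to the quinone level and then runs two rounds of conjugate nucleophilic oxygenation (Weitz–Scheffer-type attack of HOO−) and re-oxidation, each oxygen steering the next to the para-related carbon, and the cascade halts at 2 because this doubly vinylogous carboxylate is neither electrophilic nor soluble in strong lye; no stereocentre is formed.

Step 2
Reactants: 3 2,5-dihydroxy-1,4-benzoquinone; 4 docosanal
Product: 7 3-docosyl-2-hydroxy-5-methoxy-1,4-benzoquinone (target), via docosylidene trione 5 (not isolated), via docosyl dihydroxyquinone 6 (not isolated)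
Conditions: 3 (1.3 equiv), Hantzsch ester (diethyl 2,6-dimethyl-1,4-dihydropyridine-3,5-dicarboxylate, 1.05 equiv), L-proline (20 mol%), CH2Cl2, 25 °C, 16 h; then MeOH, conc. H2SO4 (5 vol%), reflux, 6 h
Reagents that add atoms: methanol, CO
Why: Proline-mediated Knoevenagel condensation of 4 at one of the two equivalent enolic C–H carbons of C2h-symmetric 3 gives the strongly electrophilic o-quinone methide 5, which the Hantzsch ester reduces by conjugate hydride transfer (organocatalytic three-component reductive alkylation), and in the now unsymmetrical 6 the acid-catalysed addition–elimination of MeOH (vinylogous Fischer esterification) occurs at C5, where the OMe can lie in the ring plane next to C6–H, and not at C2, which is flanked by the docosyl chain and C1=O; no stereocentre is formed.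

**Compound list**
1 | hydroquinone (benzene-1,4-diol) | Oc1ccc(O)cc1 | starting material
2 | disodium salt of 3 (disodium 3,6-dioxocyclohexa-1,4-diene-1,4-diolate) | [Na+].[Na+].[O-]C1=CC(=O)C([O-])=CC1=O | intermediate
3 | 2,5-dihydroxy-1,4-benzoquinone | OC1=CC(=O)C(O)=CC1=O | intermediate
4 | docosanal | CCCCCCCCCCCCCCCCCCCCCC=O | starting material
5 | 3-docosylidene-5-hydroxycyclohex-5-ene-1,2,4-trione (o-quinone methide; exocyclic C=C geometry undefined and lost on reduction) | CCCCCCCCCCCCCCCCCCCCCC=C1C(=O)C(=O)C=C(O)C1=O | intermediate
6 | 3-docosyl-2,5-dihydroxy-1,4-benzoquinone | CCCCCCCCCCCCCCCCCCCCCCC1=C(O)C(=O)C=C(O)C1=O | intermediate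
7 | 3-docosyl-2-hydroxy-5-methoxy-1,4-benzoquinone (achiral) | CCCCCCCCCCCCCCCCCCCCCCC1=C(O)C(=O)C=C(OC)C1=O | target

**Step count and weak points**
Total steps: 2. Longest linear sequence: 2.

The route has only two steps. Its three weakest points are therefore the two stages of step 2 and step 1, ranked in that order.

(a) Step 2, alkylation stage.
- Risks: a second alkylation at C6 of 6, Michael addition of a second molecule of 3 to 5, or plain reduction of 3 by the Hantzsch ester.
- Fallback: the polar C–C bond formation is replaced by a radical C–H alkylation, setting out from 3.
- Purchased tricosanoic acid is converted with DCC and H2O2 (Et2O/CH2Cl2, 0 °C) into bis(tricosanoyl) peroxide F1.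
- Compound 3 is heated with F1 in AcOH at 95 °C. O–O homolysis and loss of CO2 give the docosyl radical, which adds to a ring C–H carbon. The adduct is re-oxidised by the peroxide (peroxide alkylation of a quinone).
- The fallback comes back to the route at 6, which is then isolated and etherified as in the second stage of step 2.

(b) Step 2, etherification stage.
- Risks: formation of the dimethyl ether or of a mixture of site isomers, and interference from the by-products of the first stage.
- Fallback: the order of events is inverted, so that the position of the methyl group is fixed by the electronics of C–C bond formation and not by sterics. It sets out from 3.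
- MeOH/H2SO4 at reflux gives 2,5-dimethoxy-1,4-benzoquinone F2.
- One equivalent of aq. NaOH (then HCl) cleaves a single vinylogous ester to 2-hydroxy-5-methoxy-1,4-benzoquinone F3. The anion that forms resists a second hydrolysis.
- F3 is reductively alkylated with 4 (Hantzsch ester, L-proline, CH2Cl2) through 3-docosylidene-5-methoxycyclohex-5-ene-1,2,4-trione F4.
- Only the carbon next to the free OH is enolic, so the chain can enter only there. The fallback comes back to the route at 7.

(c) Step 1.
- Risks: a strong exotherm and over-oxidation to ring-opened acids, giving a low yield.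
- Fallback: the two ring heteroatoms are brought in by a nitrogen nucleophile under air instead of by peroxide. It sets out from 1.
- Compound 1 is aerated with 40% aq. Me2NH and Cu(OAc)2 (5 mol%) in EtOH. This gives crystalline 2,5-bis(dimethylamino)-1,4-benzoquinone F5 by oxidation and double conjugate amination.
- Hot 10% aq. H2SO4 hydrolyses both vinylogous amides. The fallback comes back to the route at 3.

**Further compounds**
F1 | step 2 | bis(tricosanoyl) peroxide | CCCCCCCCCCCCCCCCCCCCCCC(=O)OOC(=O)CCCCCCCCCCCCCCCCCCCCCC
F2 | step 2 | 2,5-dimethoxy-1,4-benzoquinone | COC1=CC(=O)C(OC)=CC1=O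
F3 | step 2 | 2-hydroxy-5-methoxy-1,4-benzoquinone | COC1=CC(=O)C(O)=CC1=O
F4 | step 2 | 3-docosylidene-5-methoxycyclohex-5-ene-1,2,4-trione | CCCCCCCCCCCCCCCCCCCCCC=C1C(=O)C(=O)C=C(OC)C1=O
F5 | step 1 | 2,5-bis(dimethylamino)-1,4-benzoquinone | CN(C)C1=CC(=O)C(N(C)C)=CC1=O
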